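**Plan**

- Cuts: (a) the ring bond C10–C11 of the 14-membered carbocycle (a CH2 joined to the methyl-bearing sp2 carbon); (b) the enoate C1=C2 (Wittig), which separates a C2–C10 aldehyde carrying the side chain from a C1/C11–C14 ylide; (c) C3–C4 with transposition of the side-chain alkene C2'=C3' (Claisen transform), leading back to geranyl acetate.
- Enabling feature: C10 is homoallylic to the ring alkene C7=C8, and C11 is the methyl-bearing carbon of the E-alkene C11=C12. C10 can therefore arise as a primary alkylborane by 9-BBN hydroboration of a terminal C7=C8–C9=C10 diene, and C11 as an E-iodoalkene, a matched pair for a one-pot hydroboration/B-alkyl Suzuki–Miyaura macrocyclization.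
- Forward order: geranyl acetate → C3' aldehyde → allylboration → prenyl terminus (cross-metathesis) → diene (methylenation) → Johnson–Claisen → aldehyde 14; pent-3-yn-1-ol → E-iodoalkene ylide 21; Wittig union to seco ester 22; the only ring is closed last.
- Stereochemistry: C4 (R) comes from reagent-controlled allylboration (carbinol C3', R), relayed by suprafacial 1,3-chirality transfer in the Claisen step. E-alkenes: C7=C8 from geranyl acetate, C2'=C3' from the chair Claisen, C1=C2 from the stabilized ylide, C11=C12 from syn-hydrozirconation with retention in the coupling.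

Key step: step 13

Remark: ring atoms are numbered C1 (ester-bearing carbon) to C14 through the stereocenter C4, and the side chain C1'–C7' is attached at C2'; (+)-B-allyldiisopinocampheylborane (the reagent derived from (−)-α-pinene) and Cp2Zr(H)Cl are assumed to be purchased reagents.

**Route**

Step 1
Reactants: 1 geranyl acetate
Product: 2 (2E,6E)-8-hydroxy-3,7-dimethylocta-2,6-dien-1-yl acetate
Conditions: SeO2 (0.2 equiv), t-BuOOH (3 equiv), salicylic acid (0.1 equiv), CH2Cl2, rt (any aldehyde 3 formed is carried into step 2)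
Reagents that add atoms: tert-butyl hydroperoxide, CC(C)(C)OO (oxygen source; the oxygen is passed on by catalytic selenium dioxide, O=[Se]=O)
Why: Catalytic SeO2 allylic oxidation (ene reaction, then [2,3]-sigmatropic shift, reoxidation by the hydroperoxide) should attack the electron-richer terminal trisubstituted alkene rather than the one deactivated by the allylic acetate, and hydroxylate its E-methyl group, as is general for isopropylidene termini.

Step 2
Reactants: 2 (2E,6E)-8-hydroxy-3,7-dimethylocta-2,6-dien-1-yl acetate
Product: 3 (2E,6E)-3,7-dimethyl-8-oxoocta-2,6-dien-1-yl acetate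
Conditions: TEMPO (0.1 equiv), PhI(OAc)2 (1.2 equiv), CH2Cl2, rt
Reagents that add atoms: none
Why: Oxoammonium (TEMPO/PhI(OAc)2) oxidation should convert the primary allylic alcohol into the enal without over-oxidation, acetate loss or alkene isomerization.

Step 3
Reactants: 3 (2E,6E)-3,7-dimethyl-8-oxoocta-2,6-dien-1-yl acetate
Product: 6 (2E,6E,8R)-3,7-dimethylundeca-2,6,10-triene-1,8-diol, via diisopinocampheylborinate 4 (not isolated), via hydroxy acetate 5 (not isolated)
Conditions: (+)-Ipc2B(allyl) (1.3 equiv), Et2O, −78 °C; then aq. NaOH (3 mol/L), 30% H2O2, 0 °C → rt; then MeOH, rt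
Reagents that add atoms: (+)-B-allyldiisopinocampheylborane, C=CCB([C@H]1C[C@H]2C[C@@H]([C@@H]1C)C2(C)C)[C@H]1C[C@H]2C[C@@H]([C@@H]1C)C2(C)C
Why: Brown allylboration proceeds through a closed chair six-membered transition state in which the isopinocampheyl groups of the (−)-α-pinene-derived reagent direct allyl transfer to the Re face of the α-methyl enal, setting C8 of 6 (the future side-chain carbon C3') as R, and the alkaline peroxide work-up oxidizes the boron–carbon bonds and, with methanol, also cleaves the acetate.

Step 4
Reactants: 6 (2E,6E,8R)-3,7-dimethylundeca-2,6,10-triene-1,8-diol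
Product: 7 (2E,6E,8R)-3,7,11-trimethyldodeca-2,6,10-triene-1,8-diol
Conditions: 2-methyl-2-butene (large excess, co-solvent), second-generation Grubbs catalyst RuCl2(=CHPh)(PCy3)(H2IMes) (3 mol%), CH2Cl2, 40 °C
Reagents that add atoms: 2-methyl-2-butene, CC=C(C)C
Why: Olefin cross-metathesis with a large excess of 2-methyl-2-butene should exchange only the monosubstituted alkene (the trisubstituted alkenes are inert to the catalyst under these conditions) and cap it as the isopropylidene group, leaving the carbinol stereocenter untouched.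

Step 5
Reactants: 7 (2E,6E,8R)-3,7,11-trimethyldodeca-2,6,10-triene-1,8-diol
Product: 8 (2E,6E,8R)-8-hydroxy-3,7,11-trimethyldodeca-2,6,10-trienal
Conditions: TEMPO (0.1 equiv), PhI(OAc)2 (1.1 equiv), CH2Cl2, 0 °C → rt
Reagents that add atoms: none
Why: TEMPO/PhI(OAc)2 oxidation is strongly selective for the unhindered primary allylic alcohol over the secondary one, so the enal should form while the C8 carbinol stereocenter is kept.

Step 6
Reactants: 8 (2E,6E,8R)-8-hydroxy-3,7,11-trimethyldodeca-2,6,10-trienal
Product: 9 (5R,6E,10E)-2,6,10-trimethyltrideca-2,6,10,12-tetraen-5-ol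
Conditions: Ph3PCH3Br (2.5 equiv), KOt-Bu (2.4 equiv), THF, 0 °C; then 8, −78 → 0 °C
Reagents that add atoms: methyltriphenylphosphonium bromide, C[P+](c1ccccc1)(c1ccccc1)c1ccccc1.[Br-]
Why: Wittig methylenation of the conjugated aldehyde (excess ylide covers the free hydroxyl as its alkoxide) should give the terminal 1,3-diene with the E-trisubstituted alkene unchanged.

Step 7
Reactants: 9 (5R,6E,10E)-2,6,10-trimethyltrideca-2,6,10,12-tetraen-5-ol
Product: 12 ethyl (3R,4E)-4,8-dimethyl-3-[(3E)-3-methylhexa-3,5-dien-1-yl]nona-4,7-dienoate, via mixed orthoester 10 (not isolated), via ketene acetal 11 (not isolated)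
Conditions: MeC(OEt)3 (8 equiv), EtCO2H (0.1 equiv), 140 °C, EtOH distilled off
Reagents that add atoms: triethyl orthoacetate, CCOC(C)(OCC)OCC
Why: In this Johnson–Claisen rearrangement the ketene acetal 11 reacts through a chair transition state with the prenyl-bearing substituent of the carbinol carbon equatorial, so the new C2'=C3' alkene is E, and because the carbon–oxygen bond breaks and the carbon–carbon bond forms on the same face of the E-allyl unit, the R carbinol stereocenter is relayed to R at the new tertiary carbon (ring C4).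

Step 8
Reactants: 12 ethyl (3R,4E)-4,8-dimethyl-3-[(3E)-3-methylhexa-3,5-dien-1-yl]nona-4,7-dienoate
Product: 14 (3R,4E)-4,8-dimethyl-3-[(3E)-3-methylhexa-3,5-dien-1-yl]nona-4,7-dienal, via aluminium hemiacetal 13 (not isolated)
Conditions: i-Bu2AlH (1.1 equiv), CH2Cl2, −78 °C; MeOH, then aq. potassium sodium tartrate
Reagents that add atoms: none
Why: Low-temperature half-reduction of the ester with i-Bu2AlH stops at the tetrahedral aluminium hemiacetal 13, which releases the aldehyde only on work-up, and the stereocenter is β to the carbonyl and cannot epimerize.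

Step 9
Reactants: 15 pent-3-yn-1-ol
Product: 17 (E)-4-iodopent-3-en-1-ol, via alkenylzirconocene 16 (not isolated)
Conditions: Cp2Zr(H)Cl (3 equiv), THF, rt → 50 °C; then iodine (THF), 0 °C; aq. Na2S2O3
Reagents that add atoms: iodine, [I][I]
Why: In this hydrozirconation–iodination the hydroxyl first consumes one equivalent of Cp2Zr(H)Cl, syn addition of zirconium–hydrogen to the alkyne under equilibrating conditions (excess reagent, mild heating) should then place zirconium on the less hindered methyl-bearing carbon, and iodinolysis with retention gives the E-iodoalkene.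

Step 10
Reactants: 17 (E)-4-iodopent-3-en-1-ol
Product: 18 (E)-2,5-diiodopent-2-ene
Conditions: PPh3 (1.3 equiv), imidazole (1.5 equiv), iodine (1.3 equiv), CH2Cl2, 0 °C → rt
Reagents that add atoms: iodine, [I][I]
Why: Appel-type iodination (PPh3/iodine/imidazole) converts the primary alcohol into the iodide by SN2 displacement of the oxyphosphonium group and does not touch the iodoalkene.

Step 11
Reactants: 18 (E)-2,5-diiodopent-2-ene; 19 methyl (triphenyl-λ5-phosphanylidene)acetate
Product: 21 methyl (5E)-6-iodo-2-(triphenyl-λ5-phosphanylidene)hept-5-enoate, via phosphonium iodide 20 (not isolated)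
Conditions: MeCN, 80 °C; then aq. NaOH (1 mol/L), CH2Cl2, rt
Reagents that add atoms: none
Why: C-alkylation of the stabilized ylide by the primary iodide (SN2; the alkenyl iodide is inert) gives phosphonium salt 20, which aqueous base deprotonates to the α-substituted stabilized ylide.

Step 12
Reactants: 14 (3R,4E)-4,8-dimethyl-3-[(3E)-3-methylhexa-3,5-dien-1-yl]nona-4,7-dienal; 21 methyl (5E)-6-iodo-2-(triphenyl-λ5-phosphanylidene)hept-5-enoate
Product: 22 methyl (2E,5R,6E)-2-[(3E)-4-iodopent-3-en-1-yl]-6,10-dimethyl-5-[(3E)-3-methylhexa-3,5-dien-1-yl]undeca-2,6,9-trienoate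
Conditions: toluene, 90 °C
Reagents that add atoms: none
Why: Wittig olefination with an α-substituted ester-stabilized ylide is under thermodynamic control through reversible oxaphosphetane formation and should give the E-enoate (ester trans to C3) with the unhindered aldehyde, while C4, the diene and the iodoalkene are inert.

Step 13
Reactants: 22 methyl (2E,5R,6E)-2-[(3E)-4-iodopent-3-en-1-yl]-6,10-dimethyl-5-[(3E)-3-methylhexa-3,5-dien-1-yl]undeca-2,6,9-trienoate
Product: 24 methyl (1E,4R,7E,11E)-7,11-dimethyl-4-[(2E)-6-methylhepta-2,5-dien-2-yl]cyclotetradeca-1,7,11-triene-1-carboxylate, via alkylborane 23 (not isolated)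
Conditions: 9-BBN-H (1.5 equiv), THF, 0 °C → rt; then syringe-pump addition to Pd(dppf)Cl2 (0.2 equiv), AsPh3 (0.4 equiv), Cs2CO3 (4 equiv), DMF/THF/H2O (degassed), 50 °C, final concentration about 1 mmol/L
Reagents that add atoms: none
Why: 9-BBN-H adds its boron to the terminal carbon C10 of the C7=C8–C9=C10 diene (anti-Markovnikov, syn) to give the homoallylic trialkylborane 23; base then turns 23 into a borate, zerovalent palladium (formed from Pd(dppf)Cl2) inserts into the carbon–iodine bond at C11, the primary alkyl group passes from boron to palladium within the same molecule, and reductive elimination forms C10–C11. The closest known reaction types are the hydroboration of 4,4-disubstituted 1,3-dienes to homoallylboranes and the B-alkyl Suzuki–Miyaura macrocyclization of boryl-terminated alkenyl iodides. The 14-membered carbocycle (C1–C14) is closed by carbon–carbon reductive elimination from a 15-membered palladacycle, with the alkene C11=C12 endocyclic. No stereocenter is created: C4 is remote and untouched, and the E geometry at C11=C12 is controlled by the iodoalkene because oxidative addition and reductive elimination both proceed with retention. The step needs chemoselective hydroboration and ring closure in preference to oligomerization: the first is secured by the steric demand of 9-BBN and by the diene terminus being the only monosubstituted alkene (the trisubstituted alkenes, the enoate and the iodoalkene are too hindered), the second by slow addition at high dilution, by the fast transmetalation of a primary alkyl group with the dppf/AsPh3 system (which also suppresses β-hydride elimination), and by the three E-trisubstituted alkenes that limit the conformational freedom of the seco chain.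

**Compound list**

1 | geranyl acetate, (2E)-3,7-dimethylocta-2,6-dien-1-yl acetate | CC(C)=CCC/C(C)=C/COC(C)=O | starting material
2 | (2E,6E)-8-hydroxy-3,7-dimethylocta-2,6-dien-1-yl acetate | OC/C(C)=C/CC/C(C)=C/COC(C)=O | intermediate
3 | (2E,6E)-3,7-dimethyl-8-oxoocta-2,6-dien-1-yl acetate | O=C/C(C)=C/CC/C(C)=C/COC(C)=O | intermediate
4 | (2E,6E,8R)-1-acetoxy-3,7-dimethylundeca-2,6,10-trien-8-yl diisopinocampheylborinate | C=CC[C@@H](OB([C@H]1C[C@H]2C[C@@H]([C@@H]1C)C2(C)C)[C@H]1C[C@H]2C[C@@H]([C@@H]1C)C2(C)C)/C(C)=C/CC/C(C)=C/COC(C)=O | intermediate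
5 | (2E,6E,8R)-8-hydroxy-3,7-dimethylundeca-2,6,10-trien-1-yl acetate | C=CC[C@@H](O)/C(C)=C/CC/C(C)=C/COC(C)=O | intermediate
6 | (2E,6E,8R)-3,7-dimethylundeca-2,6,10-triene-1,8-diol | C=CC[C@@H](O)/C(C)=C/CC/C(C)=C/CO | intermediate
7 | (2E,6E,8R)-3,7,11-trimethyldodeca-2,6,10-triene-1,8-diol | CC(C)=CC[C@@H](O)/C(C)=C/CC/C(C)=C/CO | intermediate
8 | (2E,6E,8R)-8-hydroxy-3,7,11-trimethyldodeca-2,6,10-trienal | CC(C)=CC[C@@H](O)/C(C)=C/CC/C(C)=C/C=O | intermediate
9 | (5R,6E,10E)-2,6,10-trimethyltrideca-2,6,10,12-tetraen-5-ol | CC(C)=CC[C@@H](O)/C(C)=C/CC/C(C)=C/C=C | intermediate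
10 | mixed orthoester of 9 (1,1-diethoxyethyl ether) | CC(C)=CC[C@@H](OC(C)(OCC)OCC)/C(C)=C/CC/C(C)=C/C=C | intermediate
11 | ketene acetal of 9 (1-ethoxyvinyl ether) | CC(C)=CC[C@@H](OC(=C)OCC)/C(C)=C/CC/C(C)=C/C=C | intermediate
12 | ethyl (3R,4E)-4,8-dimethyl-3-[(3E)-3-methylhexa-3,5-dien-1-yl]nona-4,7-dienoate | CCOC(=O)C[C@H](/C(C)=C/CC=C(C)C)CC/C(C)=C/C=C | intermediate
13 | aluminium hemiacetal of 12 (diisobutylaluminium 1-ethoxyalkoxide) | CCOC(O[Al](CC(C)C)CC(C)C)C[C@H](/C(C)=C/CC=C(C)C)CC/C(C)=C/C=C | intermediate
14 | (3R,4E)-4,8-dimethyl-3-[(3E)-3-methylhexa-3,5-dien-1-yl]nona-4,7-dienal | O=CC[C@H](/C(C)=C/CC=C(C)C)CC/C(C)=C/C=C | intermediate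
15 | pent-3-yn-1-ol | CC#CCCO | starting material
16 | alkenylzirconocene from 15 (zirconium on the methyl-bearing carbon and on oxygen; cyclopentadienyl ligands drawn σ-bonded) | C/C(=C\CCO[Zr](Cl)(C1C=CC=C1)C1C=CC=C1)[Zr](Cl)(C1C=CC=C1)C1C=CC=C1 | intermediate
17 | (E)-4-iodopent-3-en-1-ol | C/C(I)=C\CCO | intermediate
18 | (E)-2,5-diiodopent-2-ene | ICC/C=C(\C)I | intermediate
19 | methyl (triphenyl-λ5-phosphanylidene)acetate | COC(=O)C=P(c1ccccc1)(c1ccccc1)c1ccccc1 | starting material
20 | [(5E)-6-iodo-1-methoxy-1-oxohept-5-en-2-yl]triphenylphosphonium iodide | COC(=O)C(CC/C=C(\C)I)[P+](c1ccccc1)(c1ccccc1)c1ccccc1.[I-] | intermediate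
21 | methyl (5E)-6-iodo-2-(triphenyl-λ5-phosphanylidene)hept-5-enoate | COC(=O)C(CC/C=C(\C)I)=P(c1ccccc1)(c1ccccc1)c1ccccc1 | intermediate
22 | methyl (2E,5R,6E)-2-[(3E)-4-iodopent-3-en-1-yl]-6,10-dimethyl-5-[(3E)-3-methylhexa-3,5-dien-1-yl]undeca-2,6,9-trienoate | COC(=O)/C(=C/C[C@H](/C(C)=C/CC=C(C)C)CC/C(C)=C/C=C)CC/C=C(\C)I | intermediate
23 | B-alkyl-9-BBN from 22 (9-borabicyclo[3.3.1]nonan-9-yl group on the former terminal diene carbon, C10) | COC(=O)/C(=C/C[C@H](/C(C)=C/CC=C(C)C)CC/C(C)=C/CCB1C2CCCC1CCC2)CC/C=C(\C)I | intermediate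
24 | methyl (1E,4R,7E,11E)-7,11-dimethyl-4-[(2E)-6-methylhepta-2,5-dien-2-yl]cyclotetradeca-1,7,11-triene-1-carboxylate | COC(=O)/C1=C/C[C@H](/C(C)=C/CC=C(C)C)CC/C(C)=C/CC/C(C)=C/CC1 | target

**Summary**

Total step count: 13. Longest linear sequence: 10 steps (steps 1 to 8, 12 and 13).

Steps most likely to fail, with fallbacks:

Step 7. The hot, weakly acidic medium may ionize the allylic carbon–oxygen bond (dehydration to a conjugated triene) or degrade the terminal diene before the rearrangement takes place, and chirality transfer would then be lost with the material. The fallback sets out from 9 and comes back at 12. Acetylation (Ac2O, Et3N, DMAP, CH2Cl2) should give the acetate F1. Enolization and O-silylation (LiN(i-Pr)2, Me3SiCl, THF, −78 °C) should give the silyl ketene acetal F2, which is expected to rearrange on warming to room temperature (Ireland–Claisen, same chair and same sense of chirality transfer) to the silyl ester F3. Aqueous work-up should free the acid F4, and iodoethane with K2CO3 in DMF should return ethyl ester 12.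

Step 11. Substitution at the unactivated homoallylic iodide may be slow enough that the ylide acts as a base and elimination to a 1,3-diene takes over, or alkylation may stay incomplete. The fallback sets out from 18 and comes back at 22, replacing steps 11 and 12. The sodium enolate of trimethyl phosphonoacetate (NaH, THF/DMF, 0 → 50 °C), a better nucleophile and a weaker base towards elimination, is alkylated by 18 to give the phosphonate F5. Horner–Wadsworth–Emmons olefination of aldehyde 14 with F5 (LiCl, DBU, MeCN, rt) should then give seco ester 22; the E/Z selectivity is expected to be lower than in the Wittig route, so chromatographic removal of the Z isomer is planned.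

Step 13. Intermolecular coupling may outrun ring closure (oligomers), or hydroboration may not stop cleanly at the diene terminus, so that the borane is consumed by protodeboronation before it cyclizes. The fallback sets out from 12 and comes back at 24: it forms C10–C11 between two fragments by the same coupling chemistry and closes the ring at the enoate C1=C2 instead. Reduction of 12 (LiAlH4, Et2O, 0 °C) should give the alcohol F6. Hydroboration of its diene terminus (9-BBN-H, 1.3 equiv, THF) should give the borane F7, which is coupled with the phosphonate F5 of the preceding fallback (Pd(dppf)Cl2, AsPh3, Cs2CO3, DMF/H2O, rt) to give the hydroxy phosphonate F8. Oxidation (Dess–Martin periodinane, CH2Cl2) should give the aldehyde F9. Intramolecular Horner–Wadsworth–Emmons olefination at high dilution (LiCl, DBU, MeCN) should then close the 14-membered ring to 24; the geometry at C1=C2 has to be checked and the isomers separated if both form.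

**Further compounds**

F1 | step 7 | (5R,6E,10E)-2,6,10-trimethyltrideca-2,6,10,12-tetraen-5-yl acetate | CC(C)=CC[C@@H](OC(C)=O)/C(C)=C/CC/C(C)=C/C=C
F2 | step 7 | silyl ketene acetal of F1 (1-(trimethylsilyloxy)vinyl ether of 9) | CC(C)=CC[C@@H](OC(=C)O[Si](C)(C)C)/C(C)=C/CC/C(C)=C/C=C
F3 | step 7 | trimethylsilyl (3R,4E)-4,8-dimethyl-3-[(3E)-3-methylhexa-3,5-dien-1-yl]nona-4,7-dienoate | C[Si](C)(C)OC(=O)C[C@H](/C(C)=C/CC=C(C)C)CC/C(C)=C/C=C
F4 | step 7 | (3R,4E)-4,8-dimethyl-3-[(3E)-3-methylhexa-3,5-dien-1-yl]nona-4,7-dienoic acid | OC(=O)C[C@H](/C(C)=C/CC=C(C)C)CC/C(C)=C/C=C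
F5 | step 11 | methyl (5E)-2-(dimethoxyphosphoryl)-6-iodohept-5-enoate | COC(=O)C(CC/C=C(\C)I)P(=O)(OC)OC
F6 | step 13 | (3R,4E)-4,8-dimethyl-3-[(3E)-3-methylhexa-3,5-dien-1-yl]nona-4,7-dien-1-ol | OCC[C@H](/C(C)=C/CC=C(C)C)CC/C(C)=C/C=C
F7 | step 13 | B-alkyl-9-BBN from F6 (boron on the former terminal diene carbon) | OCC[C@H](/C(C)=C/CC=C(C)C)CC/C(C)=C/CCB1C2CCCC1CCC2
F8 | step 13 | methyl (5E,9E,13R,14E)-2-(dimethoxyphosphoryl)-13-(2-hydroxyethyl)-6,10,14,18-tetramethylnonadeca-5,9,14,17-tetraenoate | COC(=O)C(P(=O)(OC)OC)CC/C=C(\C)CC/C=C(\C)CC[C@H](CCO)/C(C)=C/CC=C(C)C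
F9 | step 13 | methyl (5E,9E,13R,14E)-2-(dimethoxyphosphoryl)-6,10,14,18-tetramethyl-13-(2-oxoethyl)nonadeca-5,9,14,17-tetraenoate | COC(=O)C(P(=O)(OC)OC)CC/C=C(\C)CC/C=C(\C)CC[C@H](CC=O)/C(C)=C/CC=C(C)C
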